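If the second portion of partner waits outside the flask, does the target at the end suffer?

the same everywhere: substrate 0.80 M; partner 1.44 M (in portions, 2)
- winter: free catalyst 2.4 mM; run made earlier; portions every 0.30 h
- Wednesday's: free catalyst 1.6 mM; the portions of partner follow each other after 0.30 h, the first at the start; time 6.0 h
- Saturday's: free catalyst 1.6 mM; the portions of partner follow each other after 1.0 h, the first at the start; time 6.0 h
- Thursday's: free catalyst 1.6 mM; the portions of partner follow each other after 3.0 h, the first at the start; time 6.0 h
- Tuesday's: free catalyst 1.6 mM; the portions of partner follow each other after 10 h, the first at the start; time 6.0 h
- Sunday's: free catalyst 1.6 mM; the portions of partner follow each other after 25 h, the first at the start; time 6.0 h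

winter run (percent of the substrate charged): time / min: target / % = 3.00: 0.4; 5.00: 2.5; 8.00: 1.1; 12.0: 0.6; 20.0: 4.8; 40.0: 10.9

(each reading ± 1 percentage point)

- percent here means substrate units held: one self-condensation product counts as two
- the numbers in the tables scatter with a standard deviation of 1 percentage point
- steps under discussion: catalyst intermediate C -> free catalyst + target; partner + catalyst intermediate A -> catalyst intermediate B; 2 substrate -> self-condensation product; catalyst intermediate B -> catalyst intermediate C; substrate + free catalyst -> catalyst intermediate A
- percentages count the whole charge, also what has not yet gone in
- "hardly changes" means that all values lie within two and a half points (for a concentration: within two and a half percent of the largest)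
- a step back or a flat step of under half a percent of the largest counts as no turn
- no earlier run changes the charge of free catalyst; that part of a forecast is a guess

- [target] at the end for Wednesday's, Saturday's, Thursday's, Tuesday's, Sunday's, in this order
- the shape of the row from first to last (hardly changes / rises, then falls / falls, then rises / falls all the way / rises all the way)

Ines and Paul read winter's run differently, and they start from the same slope. Between 20.0 min and 40.0 min the target climbs at a pace that gives 0.0976 M/h, once scaled to 1.6 mM of free catalyst. That scaling is a guess. The readings before the second portion sit near the scatter, so they can't part the two views.

Paul says the catalyst turns at a fixed pace, whatever the partner level. Over 6.0 h that makes 0.586 M, less than one portion of 0.720 M. So for him the row hardly changes.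

Ines says the catalyst waits as catalyst intermediate A, its resting state, until a partner molecule finds it. The rate is then pseudo-first-order in partner, and each partner molecule has the same chance per hour, 0.0678 /h. She follows one molecule. Its capture chance, the share of a portion taken up during its hours in the flask, is 33.4 % for a molecule present from the start. A portion due at 25 h comes later than the reading, so its chance is nil. Her reckoning gives 0.241 M for Sunday's flask and 0.471 M for Wednesday's.

The forecast takes her side: 0.44 M, 0.43 M, 0.37 M, 0.26 M, 0.26 M, a row that falls all the way. In its words, "The row falls, then goes flat."

The flasks give 0.538 M, 0.518 M, 0.455 M, 0.336 M, 0.336 M, so the row falls all the way. Ines has the shape, but Sunday's value stands 0.0760 M above the forecast. Paul keeps the short gaps. In Wednesday's flask the dosing makes no difference, and Saturday's lies just 0.0200 M lower.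

    catalyst intermediate C → free catalyst + target (k = 2.70 /min)
    partner + catalyst intermediate A → catalyst intermediate B (k = 1.50 /M/min)
    2 substrate → self-condensation product (k = 1.20 × 10⁻⁴ /M/min)
    catalyst intermediate B → catalyst intermediate C (k = 13.0 /min)
    substrate + free catalyst → catalyst intermediate A (k = 85.0 /M/min)

Sunday's target of 0.336 M stands low because of the dosing and the early reading together. With the dosing taken away, the whole charge going in at the start, Sunday's flask gives 0.545 M. With the early reading taken away, the reading moved to 60.0 h, Sunday's flask gives 0.756 M. Sunday's first portion shows a capture chance of 46.7 %, more than the reckoned 33.4 %, while Wednesday's charge shows 37.4 %. At the end, catalyst intermediate A held 78.5 % of the catalyst in Sunday's flask and 59.8 % in Wednesday's.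

Readings and results are calculated on assumed constants.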